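**Retrosynthetic overview**

- Feature: in ring A (C1 acetyl, C2 CH2CO2H, C3 H, C4 CO2H, C5 aroyl, C6 OH) the C6 hydroxyl lies between C5, which carries the ring B carbonyl carbon, and C1, and C4/C5 are two adjacent carbon-bearing positions. This is the substitution pattern of a 4-hydroxy-1,3-dihydroisobenzofuran, with the C4 and C5 carbons held in the ether ring as a masked keto acid.
- Endgame: target 21 ⇐ BBr3 demethylation of 20 ⇐ Pinnick oxidation of aldehyde 19 ⇐ oxidative opening (DDQ, then O2) of dihydroisobenzofuran 16 ⇐ O-methylation, saponification and ketal removal from phenol 13.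
- Key disconnection: ring A and the fused ether ring of 13 ⇐ furfuryl propargyl ether 11 by gold-catalysed furan-yne isomerisation (C4–C5, C6–C1 and C6–O formed; the furan oxygen becomes the phenol oxygen).
- 11 ⇐ copper-catalysed propargylic etherification of furfuryl alcohol 6 with propargylic acetate 10; 6 from methyl furan-3-ylacetate (C2 acetylation, ketal, C5 formylation, reduction); 10 from 2,6-dimethoxybenzaldehyde and ethynylmagnesium bromide.
- Ring order: furan and ring B are bought; the ether ring and ring A form together in step 8; the ether ring is opened again in step 11.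

Key step: step 8

Assumption: the three starting materials are taken as commercial. Every compound containing the aryl-bearing sp3 carbon is racemic, which is immaterial because that carbon becomes the ketone carbon; 20 and 21 are drawn in the open keto-acid form although a cyclic hydroxyphthalide tautomer may be present.

**Route**

Step 1
Reactants: 1 methyl 2-(furan-3-yl)acetate
Product: 2 methyl 2-(2-acetylfuran-3-yl)acetate
Conditions: Ac2O, BF3·OEt2 (cat.), CH2Cl2, 0 °C → rt
Reagents that add atoms: acetic anhydride CC(=O)OC(C)=O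
Why: Friedel–Crafts acylation of a 3-alkylfuran should go to the α-position next to the substituent (C2), where the σ-complex is stabilised by both the ring oxygen and the C3 alkyl group; any C5 isomer is removed by chromatography.

Step 2
Reactants: 2 methyl 2-(2-acetylfuran-3-yl)acetate
Product: 3 methyl 2-[2-(2-methyl-1,3-dioxolan-2-yl)furan-3-yl]acetate
Conditions: TMSOCH2CH2OTMS, TMSOTf (cat.), CH2Cl2, −78 → −20 °C; then pyridine
Reagents that add atoms: 1,2-bis(trimethylsilyloxy)ethane C[Si](C)(C)OCCO[Si](C)(C)C
Why: Noyori ketalisation is aprotic, so the methyl ester is not transesterified by free glycol and the acetyl/ester pair never meets base (which would trigger an intramolecular Claisen condensation).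

Step 3
Reactants: 3 methyl 2-[2-(2-methyl-1,3-dioxolan-2-yl)furan-3-yl]acetate
Product: 5 methyl 2-[5-formyl-2-(2-methyl-1,3-dioxolan-2-yl)furan-3-yl]acetate, via iminium chloride 4 (not isolated)
Conditions: POCl3, DMF, 0 °C → rt; then aq. NaOAc, 0 °C
Reagents that add atoms: N,N-dimethylformamide CN(C)C=O; water O
Why: Vilsmeier–Haack formylation attacks the only free α-position (C5) of the electron-rich furan, and the ketal should survive because the medium is anhydrous, the iminium acceptor formed at C5 disfavours ketal ionisation, and the hydrolysis is buffered.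

Step 4
Reactants: 5 methyl 2-[5-formyl-2-(2-methyl-1,3-dioxolan-2-yl)furan-3-yl]acetate
Product: 6 methyl 2-[5-(hydroxymethyl)-2-(2-methyl-1,3-dioxolan-2-yl)furan-3-yl]acetate
Conditions: NaBH4, MeOH, 0 °C
Reagents that add atoms: none
Why: borohydride reduction is chemoselective for the aldehyde over the methyl ester and the basic medium keeps the ketal intact.

Step 5
Reactants: 7 2,6-dimethoxybenzaldehyde; 8 ethynylmagnesium bromide
Product: 9 1-(2,6-dimethoxyphenyl)prop-2-yn-1-ol (racemic)
Conditions: THF, 0 °C → rt; then aq. NH4Cl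
Reagents that add atoms: none
Why: Grignard 1,2-addition of the acetylide to the aldehyde gives the propargylic alcohol, whose new stereocentre is uncontrolled and need not be controlled.

Step 6
Reactants: 9 1-(2,6-dimethoxyphenyl)prop-2-yn-1-ol (racemic)
Product: 10 1-(2,6-dimethoxyphenyl)prop-2-yn-1-yl acetate (racemic)
Conditions: Ac2O, Et3N, DMAP (cat.), CH2Cl2, 0 °C
Reagents that add atoms: acetic anhydride CC(=O)OC(C)=O
Why: DMAP-catalysed acylation under basic conditions installs the leaving group without ionising the electron-rich benzylic position.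

Step 7
Reactants: 6 methyl 2-[5-(hydroxymethyl)-2-(2-methyl-1,3-dioxolan-2-yl)furan-3-yl]acetate; 10 1-(2,6-dimethoxyphenyl)prop-2-yn-1-yl acetate (racemic, 1.5 equiv)
Product: 11 methyl 2-[5-({[1-(2,6-dimethoxyphenyl)prop-2-yn-1-yl]oxy}methyl)-2-(2-methyl-1,3-dioxolan-2-yl)furan-3-yl]acetate (racemic)
Conditions: Cu(MeCN)4PF6 (monovalent copper, 5 mol %), 2,6-bis(4,4-dimethyl-4,5-dihydrooxazol-2-yl)pyridine (6 mol %), iPr2NEt, ClCH2CH2Cl, 0 °C → rt, argon
Reagents that add atoms: none
Why: copper-catalysed propargylic etherification, in which the copper acetylide of 10 loses acetate to an aryl-stabilised copper allenylidene that the primary alcohol of 6 captures at the propargylic carbon; the amine-buffered medium spares the ketal, the enolisable ester (which rules out an alkoxide Williamson reaction) and the acid-sensitive furfuryl alcohol, and the achiral ligand gives the racemate.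

Step 8
Reactants: 11 methyl 2-[5-({[1-(2,6-dimethoxyphenyl)prop-2-yn-1-yl]oxy}methyl)-2-(2-methyl-1,3-dioxolan-2-yl)furan-3-yl]acetate (racemic)
Product: 13 methyl 2-[3-(2,6-dimethoxyphenyl)-4-hydroxy-5-(2-methyl-1,3-dioxolan-2-yl)-1,3-dihydroisobenzofuran-6-yl]acetate (racemic), via arene oxide 12 (not isolated)
Conditions: Ph3PAuNTf2 (monovalent gold, 3 mol %), 4 Å MS, CH2Cl2, rt
Reagents that add atoms: none
Why: This is the gold-catalysed furan-yne phenol synthesis (Hashmi phenol synthesis), whose closest precedent is the isomerisation of furfuryl propargyl ethers to 4-hydroxy-1,3-dihydroisobenzofurans: cationic gold activates the terminal alkyne, the tethered furan carbon attacks the internal alkyne carbon to give a cyclopropyl gold carbene, and the furan opens to a (Z)-dienone carbene. The carbonyl oxygen then closes on the carbene carbon, the oxepine equilibrates with arene oxide 12, and epoxide opening at the ketal-bearing carbon with loss of the proton on the former terminal alkyne carbon gives the phenol. The five-membered ether ring closes in a 5-exo-dig sense (bond C4–C5 of ring A) and ring A closes by 6π-electrocyclisation of the oxepine (bond C6–C1), the furan oxygen ending on C6. No lasting stereocentre is made: the arene oxide centres vanish on aromatisation and the propargylic centre is carried as the racemate and erased in step 11. The step needs constitutional selectivity (hydroxyl on C6 beside the aryl-bearing C5, ketal-bearing carbon as C1), which the tether enforces, and chemoselectivity for alkyne activation over ionisation of the benzylic propargylic ether or ketal loss, which the mild phosphine-gold catalyst, the dry non-coordinating medium and the electron-rich ketal-masked furan should secure.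

Step 9
Reactants: 13 methyl 2-[3-(2,6-dimethoxyphenyl)-4-hydroxy-5-(2-methyl-1,3-dioxolan-2-yl)-1,3-dihydroisobenzofuran-6-yl]acetate (racemic)
Product: 14 methyl 2-[3-(2,6-dimethoxyphenyl)-4-methoxy-5-(2-methyl-1,3-dioxolan-2-yl)-1,3-dihydroisobenzofuran-6-yl]acetate (racemic)
Conditions: MeI, K2CO3, DMF, rt
Reagents that add atoms: iodomethane CI
Why: Williamson O-methylation protects the phenol against quinone chemistry in the DDQ step with a group that the final BBr3 step removes; carbonate is too weak to enolise the arylacetate.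

Step 10
Reactants: 14 methyl 2-[3-(2,6-dimethoxyphenyl)-4-methoxy-5-(2-methyl-1,3-dioxolan-2-yl)-1,3-dihydroisobenzofuran-6-yl]acetate (racemic)
Product: 16 2-[5-acetyl-3-(2,6-dimethoxyphenyl)-4-methoxy-1,3-dihydroisobenzofuran-6-yl]acetic acid (racemic), via lithium carboxylate 15 (not isolated)
Conditions: LiOH, THF/H2O, 0 °C → rt; then 2 M HCl (pH 1), rt
Reagents that add atoms: lithium hydroxide [Li+].[OH-]; water O
Why: the ester is saponified while the acetyl is still ketal-masked, so the acetyl/ester pair never sees base, and acidification then hydrolyses the ketal in the same flask; the cyclic benzylic ether can only ionise reversibly and recloses.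

Step 11
Reactants: 16 2-[5-acetyl-3-(2,6-dimethoxyphenyl)-4-methoxy-1,3-dihydroisobenzofuran-6-yl]acetic acid (racemic)
Product: 19 2-[2-acetyl-4-(2,6-dimethoxybenzoyl)-5-formyl-3-methoxyphenyl]acetic acid, via isobenzofuran 17 (not isolated), via endoperoxide 18 (not isolated)
Conditions: DDQ, CH2Cl2, rt; filter; then O2, hν (white LED), methylene blue (cat.), 0 °C; then Me2S
Reagents that add atoms: oxygen O=O
Why: DDQ abstracts hydride from the doubly benzylic C3–H (oxocarbenium stabilised by the ring oxygen and the ortho methoxy group of ring A) and loss of a C1 proton gives the 1-arylisobenzofuran, whose [4+2] cycloaddition with singlet oxygen and Me2S reduction of the endoperoxide should give the o-aroylbenzaldehyde, the known dihydroisobenzofuran → isobenzofuran → 1,2-diacylbenzene sequence.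

Step 12
Reactants: 19 2-[2-acetyl-4-(2,6-dimethoxybenzoyl)-5-formyl-3-methoxyphenyl]acetic acid
Product: 20 4-acetyl-5-(carboxymethyl)-2-(2,6-dimethoxybenzoyl)-3-methoxybenzoic acid
Conditions: NaClO2, NaH2PO4, 2-methyl-2-butene, t-BuOH/H2O, 0 °C → rt
Reagents that add atoms: sodium chlorite [Na+].[O-]Cl=O
Why: Pinnick oxidation converts the aldehyde to the acid without touching the ketones, and the alkene scavenger traps hypochlorous acid before it can chlorinate the dimethoxyaryl ring or attack the methyl ketone.

Step 13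
Reactants: 20 4-acetyl-5-(carboxymethyl)-2-(2,6-dimethoxybenzoyl)-3-methoxybenzoic acid
Product: 21 Huanglongmycin D, 4-acetyl-5-(carboxymethyl)-2-(2,6-dihydroxybenzoyl)-3-hydroxybenzoic acid
Conditions: BBr3 (excess), CH2Cl2, −78 °C → rt; then H2O, 0 °C
Reagents that add atoms: none
Why: BBr3 cleaves all three aryl methyl ethers, each ortho to a carbonyl and so chelation-assisted, while the carboxylic acids are tied up as acyloxyboranes and released on hydrolysis.

**Compound list**

1 | methyl 2-(furan-3-yl)acetate | COC(=O)Cc1ccoc1 | starting material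
2 | methyl 2-(2-acetylfuran-3-yl)acetate | COC(=O)Cc1ccoc1C(C)=O | intermediate
3 | methyl 2-[2-(2-methyl-1,3-dioxolan-2-yl)furan-3-yl]acetate | COC(=O)Cc1ccoc1C1(C)OCCO1 | intermediate
4 | N-{[4-(2-methoxy-2-oxoethyl)-5-(2-methyl-1,3-dioxolan-2-yl)furan-2-yl]methylidene}-N-methylmethanaminium chloride | COC(=O)Cc1cc(C=[N+](C)C)oc1C1(C)OCCO1.[Cl-] | intermediate (not isolated)
5 | methyl 2-[5-formyl-2-(2-methyl-1,3-dioxolan-2-yl)furan-3-yl]acetate | COC(=O)Cc1cc(C=O)oc1C1(C)OCCO1 | intermediate
6 | methyl 2-[5-(hydroxymethyl)-2-(2-methyl-1,3-dioxolan-2-yl)furan-3-yl]acetate | COC(=O)Cc1cc(CO)oc1C1(C)OCCO1 | intermediate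
7 | 2,6-dimethoxybenzaldehyde | COc1cccc(OC)c1C=O | starting material
8 | ethynylmagnesium bromide | C#C[Mg]Br | starting material
9 | 1-(2,6-dimethoxyphenyl)prop-2-yn-1-ol (racemic) | C#CC(O)c1c(OC)cccc1OC | intermediate
10 | 1-(2,6-dimethoxyphenyl)prop-2-yn-1-yl acetate (racemic) | C#CC(OC(C)=O)c1c(OC)cccc1OC | intermediate
11 | methyl 2-[5-({[1-(2,6-dimethoxyphenyl)prop-2-yn-1-yl]oxy}methyl)-2-(2-methyl-1,3-dioxolan-2-yl)furan-3-yl]acetate (racemic) | C#CC(OCc1cc(CC(=O)OC)c(o1)C1(C)OCCO1)c1c(OC)cccc1OC | intermediate
12 | methyl 2-[3-(2,6-dimethoxyphenyl)-4,5-epoxy-5-(2-methyl-1,3-dioxolan-2-yl)-1,3,4,5-tetrahydroisobenzofuran-6-yl]acetate (arene oxide, diastereomer mixture) | COC(=O)CC1=CC2=C(C3OC13C4(C)OCCO4)C(OC2)c5c(OC)cccc5OC | intermediate (not isolated)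
13 | methyl 2-[3-(2,6-dimethoxyphenyl)-4-hydroxy-5-(2-methyl-1,3-dioxolan-2-yl)-1,3-dihydroisobenzofuran-6-yl]acetate (racemic) | COC(=O)Cc1cc2COC(c3c(OC)cccc3OC)c2c(O)c1C1(C)OCCO1 | intermediate
14 | methyl 2-[3-(2,6-dimethoxyphenyl)-4-methoxy-5-(2-methyl-1,3-dioxolan-2-yl)-1,3-dihydroisobenzofuran-6-yl]acetate (racemic) | COC(=O)Cc1cc2COC(c3c(OC)cccc3OC)c2c(OC)c1C1(C)OCCO1 | intermediate
15 | lithium 2-[3-(2,6-dimethoxyphenyl)-4-methoxy-5-(2-methyl-1,3-dioxolan-2-yl)-1,3-dihydroisobenzofuran-6-yl]acetate (racemic) | [Li+].[O-]C(=O)Cc1cc2COC(c3c(OC)cccc3OC)c2c(OC)c1C1(C)OCCO1 | intermediate (not isolated)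
16 | 2-[5-acetyl-3-(2,6-dimethoxyphenyl)-4-methoxy-1,3-dihydroisobenzofuran-6-yl]acetic acid (racemic) | OC(=O)Cc1cc2COC(c3c(OC)cccc3OC)c2c(OC)c1C(C)=O | intermediate
17 | 2-[5-acetyl-3-(2,6-dimethoxyphenyl)-4-methoxyisobenzofuran-6-yl]acetic acid | OC(=O)Cc1cc2coc(-c3c(OC)cccc3OC)c2c(OC)c1C(C)=O | intermediate (not isolated)
18 | 2-[5-acetyl-3-(2,6-dimethoxyphenyl)-4-methoxy-1,3-dihydro-1,3-epidioxyisobenzofuran-6-yl]acetic acid | OC(=O)Cc1cc2C3OOC(O3)(c4c(OC)cccc4OC)c2c(OC)c1C(C)=O | intermediate (not isolated)
19 | 2-[2-acetyl-4-(2,6-dimethoxybenzoyl)-5-formyl-3-methoxyphenyl]acetic acid | OC(=O)Cc1cc(C=O)c(C(=O)c2c(OC)cccc2OC)c(OC)c1C(C)=O | intermediate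
20 | 4-acetyl-5-(carboxymethyl)-2-(2,6-dimethoxybenzoyl)-3-methoxybenzoic acid | OC(=O)Cc1cc(C(=O)O)c(C(=O)c2c(OC)cccc2OC)c(OC)c1C(C)=O | intermediate
21 | Huanglongmycin D, 4-acetyl-5-(carboxymethyl)-2-(2,6-dihydroxybenzoyl)-3-hydroxybenzoic acid | CC(=O)c1c(CC(=O)O)cc(C(=O)O)c(C(=O)c2c(O)cccc2O)c1O | target

**Step count**

Total: 13 steps. Longest linear sequence: 11 steps (steps 1–4 and 7–13).

**Steps most likely to fail**

1. Step 8 (gold isomerisation). The Lewis-acidic catalyst may ionise the C–O bond at the aryl-bearing propargylic carbon, or the 2,6-dimethoxyphenyl group may slow the furan attack, so that fragmentation outruns cyclisation. The fallback takes the aryl group out of the cyclisation substrate and sets out from 6. Etherification with propargyl bromide and Ag2O (CH2Cl2, dark) should give methyl 2-[2-(2-methyl-1,3-dioxolan-2-yl)-5-[(prop-2-yn-1-yloxy)methyl]furan-3-yl]acetate F1. The same gold catalyst should convert this unhindered, classical substrate into methyl 2-[4-hydroxy-5-(2-methyl-1,3-dioxolan-2-yl)-1,3-dihydroisobenzofuran-6-yl]acetate F2, and MeI/K2CO3 should give methyl 2-[4-methoxy-5-(2-methyl-1,3-dioxolan-2-yl)-1,3-dihydroisobenzofuran-6-yl]acetate F3. DDQ in CH2Cl2/pH 7 buffer should abstract hydride from the benzylic CH2 ortho to the methoxy group, and water capture gives the lactol methyl 2-[3-hydroxy-4-methoxy-5-(2-methyl-1,3-dioxolan-2-yl)-1,3-dihydroisobenzofuran-6-yl]acetate F4. Its open hydroxy-aldehyde form should accept (2,6-dimethoxyphenyl)magnesium bromide F5 (excess, LaCl3·2LiCl, THF, −40 °C) to give methyl 2-[4-[(2,6-dimethoxyphenyl)(hydroxy)methyl]-5-(hydroxymethyl)-3-methoxy-2-(2-methyl-1,3-dioxolan-2-yl)phenyl]acetate F6. Cyclodehydration of this diol through the stabilised benzhydryl cation (PPTS cat., 4 Å MS, CH2Cl2) returns to the route at 14.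

2. Step 11 (DDQ, then O2). The electron-rich isobenzofuran 17 may be consumed by DDQ through cycloaddition or charge-transfer oligomerisation, or the endoperoxide 18 may rearrange instead of being reduced cleanly. The fallback avoids both species and sets out from 16. DDQ in CH2Cl2/pH 7 phosphate buffer lets water capture the oxocarbenium ion before proton loss, giving 2-[2-acetyl-4-(2,6-dimethoxybenzoyl)-5-(hydroxymethyl)-3-methoxyphenyl]acetic acid F7 (in equilibrium with its lactol). Dess–Martin periodinane oxidation of the benzylic alcohol (NaHCO3, CH2Cl2) then comes back to the route at 19.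

3. Step 7 (copper etherification). Capture of the hindered copper allenylidene by a single equivalent of a complex alcohol may be slow, letting alkyne homocoupling or acetate return dominate. The fallback replaces the copper manifold by an acid-catalysed substitution through the stabilised propargylic cation and sets out from 9. Cl3CCN with DBU (cat., CH2Cl2, 0 °C) should give 1-(2,6-dimethoxyphenyl)prop-2-yn-1-yl 2,2,2-trichloroacetimidate F8, used crude. Treatment with 6 and TMSOTf (cat.) over 4 Å MS in CH2Cl2 at −40 °C, anhydrous so the ketal is not hydrolysed, comes back to the route at 11.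

**Further compounds**

F1 | step 8 | methyl 2-[2-(2-methyl-1,3-dioxolan-2-yl)-5-[(prop-2-yn-1-yloxy)methyl]furan-3-yl]acetate | C#CCOCc1cc(CC(=O)OC)c(o1)C1(C)OCCO1
F2 | step 8 | methyl 2-[4-hydroxy-5-(2-methyl-1,3-dioxolan-2-yl)-1,3-dihydroisobenzofuran-6-yl]acetate | COC(=O)Cc1cc2COCc2c(O)c1C1(C)OCCO1
F3 | step 8 | methyl 2-[4-methoxy-5-(2-methyl-1,3-dioxolan-2-yl)-1,3-dihydroisobenzofuran-6-yl]acetate | COC(=O)Cc1cc2COCc2c(OC)c1C1(C)OCCO1
F4 | step 8 | methyl 2-[3-hydroxy-4-methoxy-5-(2-methyl-1,3-dioxolan-2-yl)-1,3-dihydroisobenzofuran-6-yl]acetate (racemic lactol) | COC(=O)Cc1cc2COC(O)c2c(OC)c1C1(C)OCCO1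
F5 | step 8 | (2,6-dimethoxyphenyl)magnesium bromide | COc1cccc(OC)c1[Mg]Br
F6 | step 8 | methyl 2-[4-[(2,6-dimethoxyphenyl)(hydroxy)methyl]-5-(hydroxymethyl)-3-methoxy-2-(2-methyl-1,3-dioxolan-2-yl)phenyl]acetate (racemic) | COC(=O)Cc1cc(CO)c(C(O)c2c(OC)cccc2OC)c(OC)c1C1(C)OCCO1
F7 | step 11 | 2-[2-acetyl-4-(2,6-dimethoxybenzoyl)-5-(hydroxymethyl)-3-methoxyphenyl]acetic acid | OC(=O)Cc1cc(CO)c(C(=O)c2c(OC)cccc2OC)c(OC)c1C(C)=O
F8 | step 7 | 1-(2,6-dimethoxyphenyl)prop-2-yn-1-yl 2,2,2-trichloroacetimidate (racemic) | C#CC(OC(=N)C(Cl)(Cl)Cl)c1c(OC)cccc1OC
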